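The numbers in the tables are calculated with made-up constants.

How strongly does the first rate of this coupling answer to the coupling partner, and how far has the birch flask come at 140 min?

| flask | starting material | coupling partner | free catalyst | time |
|---|---|---|---|---|
| larch | 50.0 mM | 55.0 mM | 0.500 mM |  |
| ash | 30.0 mM | 35.0 mM | 0.500 mM |  |
| alder | 100 mM | 55.0 mM | 0.500 mM |  |
| oak | 50.0 mM | 28.0 mM | 0.500 mM |  |
| birch | 50.0 mM | 55.0 mM | 0.500 mM | 140 min |

| run | time / min | [target] / mM |
|---|---|---|
| larch run | 1.4 | 0.6 |
| larch run | 3.1 | 2.0 |
| larch run | 7.0 | 5.0 |
| larch run | 16 | 10.5 |
| larch run | 35 | 21.4 |
| ash run | 1.4 | 0.3 |
| ash run | 3.1 | 1.4 |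
| ash run | 7.0 | 3.3 |
| ash run | 16 | 7.3 |
| ash run | 35 | 14.2 |
| alder run | 1.4 | 1.2 |
| alder run | 3.1 | 2.3 |
| alder run | 7.0 | 6.8 |
| alder run | 16 | 13.9 |
| alder run | 35 | 27.2 |
| oak run | 1.4 | 0.7 |
| oak run | 3.1 | 1.3 |
| oak run | 7.0 | 3.6 |
| oak run | 16 | 8.1 |
| oak run | 35 | 15.7 |

(each reading ± 0.3 mM)

- the power of [coupling partner] that the first rate follows, about the charge of the larch run; measure it at two percent of starting material made into target
- the power of [starting material] that the first rate follows, about the charge of the larch run; measure it at two percent of starting material made into target (one fixed amount of target, the same in the runs compared)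
- the ash run starts with 20.0 mM less of starting material and of coupling partner than the larch run, and with no target. Compared where both hold the same amount of starting material, once fifteen percent of what the ash run was charged with has turned into target, is the ash run faster, slower or alike (within a tenth)?
- target in the birch run at 140 min, as a share of the starting material charged

- Overall: starting material + coupling partner -> target, with free catalyst as catalyst.
- Constant volume, constant temperature.
- What is held in complexes is read along with the free species.
- An order is taken over about fifteen percent of the charge, up and down.

The larch and oak runs share their starting material and free catalyst and differ in coupling partner, 55.0 mM against 28.0 mM, so their columns, set side by side, show what the partner does. The row to read is 16 min, where the readings stand well above the scatter. There the larch run holds 10.5 mM of target and the oak run 8.1 mM, mean rates of 0.656 mM min⁻¹ and 0.506 mM min⁻¹. The catalyst charge divided by each rate gives the time of one turn of the cycle: 0.762 min in the larch run and 0.988 min in the oak run, which is longer than the larch turn.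

Now take a turn as a sum of waits, one of which goes inversely with [coupling partner]. The extra time in the oak run is then that wait multiplied by the ratio of the charges, 1.96, less one. This gives the partner wait, the time per turn spent on coupling partner at the larch charge, as 0.234 min. The power of [coupling partner] in the rate is the share of the turn that this wait holds, so the reckoning here commits to 0.307. In the birch flask, starting material is the limiting reagent, 50.0 mM against 55.0 mM of coupling partner, and the share asked is counted on that charge.

The forecast gives a power of 0.42 in [coupling partner] and 0.43 in [starting material], calls the ash run alike, and puts the birch flask at 90%. On the partner it says of the oak run that halving "lowers it about 0.73-fold, so its order is about 0.42". Its power is higher than the one reckoned here.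

The simulation gives 0.30 in [coupling partner] and 0.42 in [starting material], the ash run alike, and 95.6% in the birch flask.

    free catalyst + starting material → catalyst-substrate complex (114.0 M⁻¹ min⁻¹)
    catalyst-substrate complex + coupling partner → loaded catalyst (90.00 M⁻¹ min⁻¹)
    loaded catalyst → target + free catalyst (39.18 min⁻¹)
    2 starting material ⇌ idle substrate dimer, settled at all times (41.60 M⁻¹)

At the first rate of the larch run, 0.72 mM min⁻¹, a turn lasts 0.694 min, and the step of coupling partner onto the catalyst-substrate complex takes 0.202 min of it at the larch charge, a share of 0.291. The power in [coupling partner] stands at 0.30 rather than the 0.51 of the run without dimer, because pairing into idle substrate dimer lengthens the wait on starting material. Adding to that larch turn the extra wait from the partner wait of 0.234 min, an estimate from the mean rates at 16 min, gives the oak run a rate of 0.543 mM min⁻¹, and its simulated first rate is 0.55 mM min⁻¹.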